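**Retrosynthetic overview**

- Target ⇐ DDQ removal of a C5 PMB ether ⇐ angeloylation of the free C6‑OH of the tricyclic core.
- Tricyclic core ⇐ acyclic α'-hydroxy ynone aldehyde carrying a 3‑(acetoxymethyl)butenolide. One pot: Au(I) 5‑endo‑dig cycloisomerisation (furanone), then Pd(0)/InI umpolung allylation closing C6–C7 (ten‑membered ring); C6 and C7 are set here.
- Seco compound ⇐ C1–C2 union of an enyne acetylide with an α‑hydroxy aldehyde, then double oxidation.
- Butenolide aldehyde ⇐ (R)-citramalic acid (C10) plus Ir‑catalysed 2‑(alkoxycarbonyl)allylation (C8, lactone); enyne ⇐ methyl (R)-glycerate acetonide (C5).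
- Ring order: butenolide first; furanone and ten‑membered carbocycle together; the butenolide becomes the α‑methylene lactone in the same operation.

Assumption: germacrane numbering is used for positions (C1 ketone, C2=C3, C3–O–C10 bridge, C4=C15, C5 OH, C6 angelate, C7/C8 lactone fusion, C11=C13, C12 lactone C=O, C14 methyl); the given SMILES corresponds to 5S,6S,7R,8S,10R.

**Route**

Step 1
Reactants: 1 (R)-citramalic acid [(2R)-2-hydroxy-2-methylbutanedioic acid]
Product: 2 (2R)-2-methylbutane-1,2,4-triol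
Conditions: BH3·SMe2, B(OMe)3, THF, 0 °C to rt; MeOH quench
Reagents that add atoms: none
Why: Borane reduction of both carboxylic acids to primary alcohols; the quaternary carbinol (future C10) comes unchanged from the chiral pool.

Step 2
Reactants: 2 (2R)-2-methylbutane-1,2,4-triol
Product: 3 2-[(4R)-2,2,4-trimethyl-1,3-dioxolan-4-yl]ethan-1-ol
Conditions: 2,2-dimethoxypropane, acetone, TsOH (cat.), rt
Reagents that add atoms: 2,2-dimethoxypropane COC(C)(C)OC
Why: Thermodynamic ketalisation selects the five-membered 1,2-acetonide and leaves the C8 primary alcohol free; no stereocentre is touched.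

Step 3
Reactants: 3 2-[(4R)-2,2,4-trimethyl-1,3-dioxolan-4-yl]ethan-1-ol
Product: 5 (5R)-3-methylidene-5-{[(4R)-2,2,4-trimethyl-1,3-dioxolan-4-yl]methyl}oxolan-2-one, via hydroxy ester 4 (not isolated)
Conditions: allyl carbonate reagent, [Ir(cod)Cl]2/SEGPHOS/4-cyano-3-nitrobenzoic acid (cat.), Cs2CO3 (cat.), THF, 60 °C
Reagents that add atoms: methyl 2-{[(tert-butoxycarbonyl)oxy]methyl}prop-2-enoate C=C(COC(=O)OC(C)(C)C)C(=O)OC
Why: Krische iridium-catalysed transfer-hydrogenative 2-(alkoxycarbonyl)allylation of the primary alcohol followed by lactonisation; C8 is set by the chiral catalyst (ligand enantiomer chosen for the 5R lactone), independent of the remote C10 centre.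

Step 4
Reactants: 5 (5R)-3-methylidene-5-{[(4R)-2,2,4-trimethyl-1,3-dioxolan-4-yl]methyl}oxolan-2-one
Product: 6 (5S)-3-(bromomethyl)-5-{[(4R)-2,2,4-trimethyl-1,3-dioxolan-4-yl]methyl}furan-2(5H)-one
Conditions: NBS, AIBN (cat.), PhCF3, 85 °C
Reagents that add atoms: N-bromosuccinimide O=C1CCC(=O)N1Br
Why: Wohl–Ziegler allylic bromination with allylic transposition, the C7 allyl radical being trapped at the exocyclic terminus to give the conjugated primary bromide; C8 is untouched (R to S is a CIP priority change only).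

Step 5
Reactants: 6 (5S)-3-(bromomethyl)-5-{[(4R)-2,2,4-trimethyl-1,3-dioxolan-4-yl]methyl}furan-2(5H)-one
Product: 7 [(5S)-2-oxo-5-{[(4R)-2,2,4-trimethyl-1,3-dioxolan-4-yl]methyl}-2,5-dihydrofuran-3-yl]methyl acetate
Conditions: KOAc, 18-crown-6 (cat.), MeCN, rt
Reagents that add atoms: potassium acetate CC(=O)[O-].[K+]
Why: SN2 displacement masks the alkylating bromide as an allylic acetate, which survives the later alkoxide-generating alkynylation and then serves as the π-allyl precursor.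

Step 6
Reactants: 7 [(5S)-2-oxo-5-{[(4R)-2,2,4-trimethyl-1,3-dioxolan-4-yl]methyl}-2,5-dihydrofuran-3-yl]methyl acetate
Product: 8 {(5S)-5-[(2R)-2,3-dihydroxy-2-methylpropyl]-2-oxo-2,5-dihydrofuran-3-yl}methyl acetate
Conditions: AcOH/H2O (4:1), 40 °C
Reagents that add atoms: none
Why: Acid-catalysed acetonide hydrolysis; butenolide and allylic acetate are stable to aqueous acetic acid.

Step 7
Reactants: 8 {(5S)-5-[(2R)-2,3-dihydroxy-2-methylpropyl]-2-oxo-2,5-dihydrofuran-3-yl}methyl acetate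
Product: 9 {(5S)-5-[(2R)-2-hydroxy-2-methyl-3-oxopropyl]-2-oxo-2,5-dihydrofuran-3-yl}methyl acetate
Conditions: TEMPO (cat.), PhI(OAc)2, CH2Cl2, rt; used crude
Reagents that add atoms: none
Why: TEMPO/PhI(OAc)2 oxidation of the primary alcohol to the aldehyde; the tertiary alcohol is inert and the α-carbon is quaternary, so no epimerisation is possible.

Step 8
Reactants: 10 methyl (4R)-2,2-dimethyl-1,3-dioxolane-4-carboxylate
Product: 11 1-[(4R)-2,2-dimethyl-1,3-dioxolan-4-yl]-3-(trimethylsilyl)prop-2-yn-1-one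
Conditions: LiC≡CSiMe3 (1.05 equiv), THF, −78 °C; aq NH4Cl at −78 °C
Reagents that add atoms: lithium (trimethylsilyl)acetylide [Li]C#C[Si](C)(C)C
Why: Acyl substitution of the α-alkoxy ester by the acetylide stops at the ynone because the chelated tetrahedral intermediate persists at −78 °C; the stereocentre (future C5) is retained.

Step 9
Reactants: 11 1-[(4R)-2,2-dimethyl-1,3-dioxolan-4-yl]-3-(trimethylsilyl)prop-2-yn-1-one
Product: 12 (4S)-2,2-dimethyl-4-[4-(trimethylsilyl)but-1-en-3-yn-2-yl]-1,3-dioxolane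
Conditions: Ph3PCH3Br, KHMDS, THF, −78 to 0 °C
Reagents that add atoms: methyltriphenylphosphonium bromide C[P+](c1ccccc1)(c1ccccc1)c1ccccc1.[Br-]
Why: Wittig methylenation of the ynone carbonyl installs the C4=C15 methylene; the salt-free ylide at low temperature avoids epimerisation (R to S is a CIP priority change only).

Step 10
Reactants: 12 (4S)-2,2-dimethyl-4-[4-(trimethylsilyl)but-1-en-3-yn-2-yl]-1,3-dioxolane
Product: 13 (4S)-2-(4-methoxyphenyl)-4-[4-(trimethylsilyl)but-1-en-3-yn-2-yl]-1,3-dioxolane (both acetal epimers)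
Conditions: 4-MeOC6H4CH(OMe)2, CSA (cat.), CH2Cl2, 40 °C
Reagents that add atoms: 4-methoxybenzaldehyde dimethyl acetal COC(OC)c1ccc(OC)cc1
Why: Acid-catalysed transacetalisation exchanges the acetonide for the p-methoxybenzylidene acetal, driven by removal of 2,2-dimethoxypropane.

Step 11
Reactants: 13 (4S)-2-(4-methoxyphenyl)-4-[4-(trimethylsilyl)but-1-en-3-yn-2-yl]-1,3-dioxolane
Product: 14 (2S)-2-[(4-methoxyphenyl)methoxy]-3-methylidene-5-(trimethylsilyl)pent-4-yn-1-ol
Conditions: DIBAL-H, CH2Cl2, −78 to −20 °C; Rochelle salt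
Reagents that add atoms: none
Why: Regioselective reductive acetal opening: DIBAL coordinates the less hindered primary oxygen, so the PMB group ends on the secondary C5 oxygen and the primary alcohol is freed.

Step 12
Reactants: 14 (2S)-2-[(4-methoxyphenyl)methoxy]-3-methylidene-5-(trimethylsilyl)pent-4-yn-1-ol
Product: 15 (2S)-2-[(4-methoxyphenyl)methoxy]-3-methylidenepent-4-yn-1-ol
Conditions: K2CO3 (cat.), MeOH, rt
Reagents that add atoms: none
Why: Base-catalysed methanolysis of the alkynyl C–Si bond (protodesilylation) liberates the terminal alkyne.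

Step 13
Reactants: 9 {(5S)-5-[(2R)-2-hydroxy-2-methyl-3-oxopropyl]-2-oxo-2,5-dihydrofuran-3-yl}methyl acetate; 15 (2S)-2-[(4-methoxyphenyl)methoxy]-3-methylidenepent-4-yn-1-ol
Product: 16 {(5S)-5-[(2R,3RS,7S)-2,3,8-trihydroxy-7-[(4-methoxyphenyl)methoxy]-2-methyl-6-methylideneoct-4-yn-1-yl]-2-oxo-2,5-dihydrofuran-3-yl}methyl acetate
Conditions: 15 (2.2 equiv), n-BuLi (4.4 equiv), THF, −78 °C; CeCl3; then 9, −78 °C; aq NH4Cl at −78 °C
Reagents that add atoms: none
Why: 1,2-Addition of a weakly basic alkynylcerium reagent to the aldehyde, which is far more electrophilic than the butenolide or acetate at −78 °C (one equivalent is quenched by the tertiary OH and recovered as 15); the new C1 carbinol is an epimer mixture that is oxidised next.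

Step 14
Reactants: 16 {(5S)-5-[(2R,3RS,7S)-2,3,8-trihydroxy-7-[(4-methoxyphenyl)methoxy]-2-methyl-6-methylideneoct-4-yn-1-yl]-2-oxo-2,5-dihydrofuran-3-yl}methyl acetate
Product: 17 {(5S)-5-[(2R,7S)-2-hydroxy-7-[(4-methoxyphenyl)methoxy]-2-methyl-6-methylidene-3,8-dioxooct-4-yn-1-yl]-2-oxo-2,5-dihydrofuran-3-yl}methyl acetate
Conditions: Dess–Martin periodinane, NaHCO3, CH2Cl2, 0 °C to rt; used at once
Reagents that add atoms: none
Why: Dess–Martin oxidation converts the propargylic alcohol to the ynone and the primary alcohol to the aldehyde in one pass while the tertiary alcohol is inert; the buffered non-basic medium preserves the α-alkoxy aldehyde centre (C5).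

Step 15
Reactants: 17 {(5S)-5-[(2R,7S)-2-hydroxy-7-[(4-methoxyphenyl)methoxy]-2-methyl-6-methylidene-3,8-dioxooct-4-yn-1-yl]-2-oxo-2,5-dihydrofuran-3-yl}methyl acetate
Product: 19 6-O-desangeloyl-5-O-(4-methoxybenzyl) derivative of 21 (tricycle with free C6-OH; all five stereocentres as in 21), via furanone aldehyde 18 (not isolated)
Conditions: (Ph3P)AuNTf2 (5 mol %), THF, rt; then dilute to 2 mM, Pd(PPh3)4 (10 mol %), InI (2 equiv), THF/MeOH, rt
Reagents that add atoms: none
Why: Proposed new method: Au(I)-catalysed 5-endo-dig cycloisomerisation of the α'-hydroxy ynone first gives the 3(2H)-furanone (removing the ketone that an allylmetal could attack), then Pd(0) ionises the allylic acetate and InI reduces the π-allyl to an allylindium (Araki Pd/InI umpolung allylation; closest precedents are Barbier macrocyclisations of bromomethyl butenolides), which adds through C7 to the tethered aldehyde in a chair transition state anti to the C8 side chain (trans lactone), the ring-locked E allyl geometry giving the anti C6/C7 relationship and indium chelation to the C5 OPMB group giving 5,6-syn.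

Step 16
Reactants: 19 6-O-desangeloyl-5-O-(4-methoxybenzyl) derivative of 21
Product: 20 5-O-(4-methoxybenzyl) ether of 21
Conditions: angelic acid, 2,4,6-trichlorobenzoyl chloride, Et3N, toluene, rt; then 19, 75 °C
Reagents that add atoms: angelic acid [(Z)-2-methylbut-2-enoic acid] C/C=C(C)\C(=O)O
Why: Yamaguchi-type esterification through the preformed mixed anhydride acylates the only free hydroxyl (C6) without Z to E isomerisation of the angelate; no stereocentre changes.

Step 17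
Reactants: 20 5-O-(4-methoxybenzyl) ether of 21
Product: 21 (5S,6S,7R,8S,10R)-6-angeloyloxy-3,10-epoxy-5-hydroxy-1-oxogermacra-2,4(15),11(13)-trien-12,8-olide (target)
Conditions: DDQ, CH2Cl2/pH 7 buffer, 0 °C to rt
Reagents that add atoms: none
Why: Oxidative PMB ether cleavage by DDQ frees the C5 hydroxyl under neutral conditions that leave the angelate, furanone and α-methylene lactone untouched.

**Compound list**

1 | (R)-citramalic acid [(2R)-2-hydroxy-2-methylbutanedioic acid] | OC(=O)C[C@@](C(=O)O)(C)O | starting material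
2 | (2R)-2-methylbutane-1,2,4-triol | OCC[C@@](CO)(C)O | intermediate
3 | 2-[(4R)-2,2,4-trimethyl-1,3-dioxolan-4-yl]ethan-1-ol | OCC[C@@]1(C)OC(C)(C)OC1 | intermediate
4 | methyl (4R)-4-hydroxy-2-methylidene-5-[(4R)-2,2,4-trimethyl-1,3-dioxolan-4-yl]pentanoate | C=C(C[C@@H](O)C[C@@]1(C)OC(C)(C)OC1)C(=O)OC | intermediate
5 | (5R)-3-methylidene-5-{[(4R)-2,2,4-trimethyl-1,3-dioxolan-4-yl]methyl}oxolan-2-one | C=C1C(=O)O[C@@H](C[C@@]2(C)OC(C)(C)OC2)C1 | intermediate
6 | (5S)-3-(bromomethyl)-5-{[(4R)-2,2,4-trimethyl-1,3-dioxolan-4-yl]methyl}furan-2(5H)-one | BrCC1=C[C@H](C[C@@]2(C)OC(C)(C)OC2)OC1=O | intermediate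
7 | [(5S)-2-oxo-5-{[(4R)-2,2,4-trimethyl-1,3-dioxolan-4-yl]methyl}-2,5-dihydrofuran-3-yl]methyl acetate | CC(=O)OCC1=C[C@H](C[C@@]2(C)OC(C)(C)OC2)OC1=O | intermediate
8 | {(5S)-5-[(2R)-2,3-dihydroxy-2-methylpropyl]-2-oxo-2,5-dihydrofuran-3-yl}methyl acetate | CC(=O)OCC1=C[C@H](C[C@@](C)(O)CO)OC1=O | intermediate
9 | {(5S)-5-[(2R)-2-hydroxy-2-methyl-3-oxopropyl]-2-oxo-2,5-dihydrofuran-3-yl}methyl acetate | CC(=O)OCC1=C[C@H](C[C@@](C)(O)C=O)OC1=O | intermediate
10 | methyl (4R)-2,2-dimethyl-1,3-dioxolane-4-carboxylate | COC(=O)[C@H]1COC(C)(C)O1 | starting material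
11 | 1-[(4R)-2,2-dimethyl-1,3-dioxolan-4-yl]-3-(trimethylsilyl)prop-2-yn-1-one | C[Si](C)(C)C#CC(=O)[C@H]1COC(C)(C)O1 | intermediate
12 | (4S)-2,2-dimethyl-4-[4-(trimethylsilyl)but-1-en-3-yn-2-yl]-1,3-dioxolane | C[Si](C)(C)C#CC(=C)[C@H]1COC(C)(C)O1 | intermediate
13 | (4S)-2-(4-methoxyphenyl)-4-[4-(trimethylsilyl)but-1-en-3-yn-2-yl]-1,3-dioxolane (both acetal epimers) | C[Si](C)(C)C#CC(=C)[C@H]1COC(c2ccc(OC)cc2)O1 | intermediate
14 | (2S)-2-[(4-methoxyphenyl)methoxy]-3-methylidene-5-(trimethylsilyl)pent-4-yn-1-ol | C[Si](C)(C)C#CC(=C)[C@H](OCc1ccc(OC)cc1)CO | intermediate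
15 | (2S)-2-[(4-methoxyphenyl)methoxy]-3-methylidenepent-4-yn-1-ol | C#CC(=C)[C@H](OCc1ccc(OC)cc1)CO | intermediate
16 | {(5S)-5-[(2R,3RS,7S)-2,3,8-trihydroxy-7-[(4-methoxyphenyl)methoxy]-2-methyl-6-methylideneoct-4-yn-1-yl]-2-oxo-2,5-dihydrofuran-3-yl}methyl acetate | CC(=O)OCC1=C[C@H](C[C@@](C)(O)C(O)C#CC(=C)[C@H](OCc2ccc(OC)cc2)CO)OC1=O | intermediate
17 | {(5S)-5-[(2R,7S)-2-hydroxy-7-[(4-methoxyphenyl)methoxy]-2-methyl-6-methylidene-3,8-dioxooct-4-yn-1-yl]-2-oxo-2,5-dihydrofuran-3-yl}methyl acetate | CC(=O)OCC1=C[C@H](C[C@@](C)(O)C(=O)C#CC(=C)[C@H](OCc2ccc(OC)cc2)C=O)OC1=O | intermediate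
18 | [(5S)-5-{[(2R)-5-{(3S)-3-[(4-methoxyphenyl)methoxy]-4-oxobut-1-en-2-yl}-2-methyl-3-oxo-2,3-dihydrofuran-2-yl]methyl}-2-oxo-2,5-dihydrofuran-3-yl]methyl acetate | CC(=O)OCC1=C[C@H](C[C@@]2(C)OC(=CC2=O)C(=C)[C@H](OCc3ccc(OC)cc3)C=O)OC1=O | intermediate
19 | 6-O-desangeloyl-5-O-(4-methoxybenzyl) derivative of 21 (tricycle with free C6-OH; all five stereocentres as in 21) | C=C1C(=O)O[C@H]2C[C@@]3(C)OC(=CC3=O)C(=C)[C@H](OCc4ccc(OC)cc4)[C@@H](O)[C@H]12 | intermediate
20 | 5-O-(4-methoxybenzyl) ether of 21 | C=C1C(=O)O[C@H]2C[C@@]3(C)OC(=CC3=O)C(=C)[C@H](OCc4ccc(OC)cc4)[C@@H](OC(=O)/C(C)=C\C)[C@H]12 | intermediate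
21 | (5S,6S,7R,8S,10R)-6-angeloyloxy-3,10-epoxy-5-hydroxy-1-oxogermacra-2,4(15),11(13)-trien-12,8-olide (CNP0120053.1) | C=C1C(=O)O[C@H]2C[C@@]3(C)OC(=CC3=O)C(=C)[C@H](O)[C@@H](OC(=O)/C(C)=C\C)[C@H]12 | target

**Step count and risks**

Total steps: 17 (west branch 1–7, east branch 8–12, union and endgame 13–17). Longest linear sequence: 12 (steps 1–7, then 13–17).

The three steps most likely to fail:

Step 15 (one-pot furanone formation and Pd/In ring closure; medium-ring yield and C6/C7 selectivity are unproven). The fallback sets out from bromide 6 and alkyne 15 and returns at 20. It makes the C6–C7 bond intermolecularly and closes the ring at C1–C2 instead.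
- Dess–Martin oxidation of 15 gives (2S)-2-[(4-methoxyphenyl)methoxy]-3-methylidenepent-4-ynal F5.
- Indium-mediated Barbier allylation of F5 with 6 (In, THF/H2O; same chair and chelate model, no ring strain) gives the α-methylene lactone C6 alcohol F6.
- The angelic mixed anhydride converts it to the C6 angelate F7.
- Aqueous acetic acid removes the acetonide to give the diol F8.
- TEMPO/PhI(OAc)2 gives the α-hydroxy aldehyde F9.
- NIS with catalytic AgNO3 gives the iodoalkyne F10.
- CrCl2 with catalytic NiCl2 at high dilution (Nozaki–Hiyama–Kishi alkynylation) closes the ten-membered ring to the macrocyclic propargylic alcohol F11.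
- MnO2 gives the macrocyclic ynone F12, and catalytic (Ph3P)AuNTf2 triggers the transannular 5-endo-dig oxa-Michael addition to 20.

Step 4 (radical bromination with allylic transposition; ring C–H abstraction or the wrong bromide regioisomer could compete). The fallback sets out from alcohol 3 and returns at 6, bypassing steps 3 and 4.
- TEMPO/PhI(OAc)2 oxidation gives 2-[(4R)-2,2,4-trimethyl-1,3-dioxolan-4-yl]acetaldehyde F1.
- Catalytic enantioselective vinylzinc addition (divinylzinc, MIB ligand) gives (2S)-1-[(4R)-2,2,4-trimethyl-1,3-dioxolan-4-yl]but-3-en-2-ol F2.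
- Esterification with 2-(bromomethyl)acrylic acid (carbodiimide, no DMAP) gives (2S)-1-[(4R)-2,2,4-trimethyl-1,3-dioxolan-4-yl]but-3-en-2-yl 2-(bromomethyl)prop-2-enoate F3.
- Ring-closing metathesis (Hoveyda–Grubbs II, toluene, 80 °C) closes the butenolide to 6.

Step 13 (a basic acetylide and three alkoxides next to an electrophilic butenolide acetate). The fallback sets out from alkyne 15 and aldehyde 9 and returns at 16.
- NIS with catalytic AgNO3 converts 15 into (2S)-5-iodo-2-[(4-methoxyphenyl)methoxy]-3-methylidenepent-4-yn-1-ol F4.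
- F4 is coupled with 9 by Nozaki–Hiyama–Kishi alkynylation (CrCl2, catalytic NiCl2, THF). The chromium(III) acetylide is non-basic, tolerates the free hydroxyls, and leaves the allylic acetate alone, giving 16 directly.

Further compounds
F1 | step 4 | 2-[(4R)-2,2,4-trimethyl-1,3-dioxolan-4-yl]acetaldehyde | O=CC[C@@]1(C)OC(C)(C)OC1
F2 | step 4 | (2S)-1-[(4R)-2,2,4-trimethyl-1,3-dioxolan-4-yl]but-3-en-2-ol | C=C[C@@H](O)C[C@@]1(C)OC(C)(C)OC1
F3 | step 4 | (2S)-1-[(4R)-2,2,4-trimethyl-1,3-dioxolan-4-yl]but-3-en-2-yl 2-(bromomethyl)prop-2-enoate | C=C(CBr)C(=O)O[C@H](C=C)C[C@@]1(C)OC(C)(C)OC1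
F4 | step 13 | (2S)-5-iodo-2-[(4-methoxyphenyl)methoxy]-3-methylidenepent-4-yn-1-ol | IC#CC(=C)[C@H](OCc1ccc(OC)cc1)CO
F5 | step 15 | (2S)-2-[(4-methoxyphenyl)methoxy]-3-methylidenepent-4-ynal | C#CC(=C)[C@H](OCc1ccc(OC)cc1)C=O
F6 | step 15 | α-methylene lactone C6 alcohol (acyclic adduct of 6 and F5; C5 to C8 and C10 configured as in 21) | C=C1C(=O)O[C@@H](C[C@@]2(C)OC(C)(C)OC2)[C@@H]1[C@H](O)[C@@H](OCc1ccc(OC)cc1)C(=C)C#C
F7 | step 15 | C6 angelate of F6 | C=C1C(=O)O[C@@H](C[C@@]2(C)OC(C)(C)OC2)[C@@H]1[C@H](OC(=O)/C(C)=C\C)[C@@H](OCc1ccc(OC)cc1)C(=C)C#C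
F8 | step 15 | diol from acetonide cleavage of F7 | C=C1C(=O)O[C@@H](C[C@@](C)(O)CO)[C@@H]1[C@H](OC(=O)/C(C)=C\C)[C@@H](OCc1ccc(OC)cc1)C(=C)C#C
F9 | step 15 | α-hydroxy aldehyde from F8 | C=C1C(=O)O[C@@H](C[C@@](C)(O)C=O)[C@@H]1[C@H](OC(=O)/C(C)=C\C)[C@@H](OCc1ccc(OC)cc1)C(=C)C#C
F10 | step 15 | iodoalkyne from F9 | C=C1C(=O)O[C@@H](C[C@@](C)(O)C=O)[C@@H]1[C@H](OC(=O)/C(C)=C\C)[C@@H](OCc1ccc(OC)cc1)C(=C)C#CI
F11 | step 15 | macrocyclic propargylic alcohol (ten-membered ring; C1 carbinol epimers) | C=C1C(=O)O[C@H]2C[C@@](C)(O)C(O)C#CC(=C)[C@H](OCc3ccc(OC)cc3)[C@@H](OC(=O)/C(C)=C\C)[C@H]12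
F12 | step 15 | macrocyclic α'-hydroxy ynone | C=C1C(=O)O[C@H]2C[C@@](C)(O)C(=O)C#CC(=C)[C@H](OCc3ccc(OC)cc3)[C@@H](OC(=O)/C(C)=C\C)[C@H]12
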